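In this flask the dissolved gas started from none and could not rise above saturation, so it could not consume the starting material faster than one fixed clock allows.

starting material 0.0010 M; gas phase 0.092 mM (held); time 25 s

- amount of target and crystals together at 25 s, in percent of the starting material charged
- concentration of dissolved gas in solution at 25 s, in percent of saturation

    gas phase ⇌ dissolved gas, rate k1*(csat - [dissolved gas]) (k1 = 13 /s, csat = 0.092 mM)
    starting material + dissolved gas → target (k2 = 650 /M/s)
    dissolved gas + target → over-reacted product (k3 = 1200 /M/s)
    crystals ⇌ target, rate k4*(cs4 - [target]) while solid is left; crystals form when [target] > cs4 (cs4 = 0.011 mM, k4 = 8.0 /s)
    starting material + target → side product (k5 = 73 /M/s)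

- percentages count the starting material that a species holds: one side product counts as two
- target is meant together with its crystals
- solid, in amounts per volume of the solution: crystals
- at the start none of the gas is dissolved
- run time (flask): 25 s

I called the rate constant of the second step times the saturation concentration the saturated clock, 0.0598 /s, a pseudo-first-order constant for the starting material. If all of the converted material survived as target, the clock gave my ceiling. For the zero of the scale I put the target as exposed as the starting material: no crystals, gas at saturation, attack at 0.110 /s, side product set aside. That gave my floor.

To tighten the bracket, I noted that crystals exchange at 8.0 /s, faster than that attack, so I held c(target) at 0.011 mM. The steady drain then cost 3.04% to over-reaction, and I estimated 2.01% of target lost to side product, reckoned at that held c(target) with the starting material as charged. Transfer at 13 /s also outran uptake at 0.650 /s, so I balanced the two for c(dissolved gas) at the asked time and got 98.8%.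

| Mark | y |
|---|---|
| Ceiling | 77.6% |
| My estimate | 72.5% |
| Forecast | 70.6% |
| Floor | 19.0% |

The forecast, with 98.8% for the gas, lay inside the bracket and below my estimate; its grounds included this: “Crystallisation holds dissolved target near 0.012–0.018 mM”.

The flask gave 70.5% and 98.8%. By 12.5 s it held 47.8% as target and crystals, with dissolved target at 130% of saturation. Half of the crystal growth up to the asked time was done by 8.54 s. The clock left 22.4% of the starting material at the asked time, and the flask held 23%. The gap under the ceiling was 7.1 percentage points, while the flask held 3.86% as over-reacted product and 2.85% as side product.

For the neighbour read at 1.5 min, the clock set the ceiling at 99.5%, and the drain to over-reaction came to 10.9% of the charge. The computed neighbour gave 84.1%, with 11.9% over-reacted.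

The constants belong to no real substance; the run is a simulation.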